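**Assumptions:** the geranyl group is (E)-geranyl, and a recombinant flavanone 3-hydroxylase accepts the 6-geranyl, 4'-OMe flavanone.

## Retrosynthetic overview
1. The 3-OH and the trans-(2R,3R) relationship come last. Flavanone 3-hydroxylase (a Fe(II)/2-oxoglutarate-dependent dioxygenase) converts (2S)-4'-O-methyldiplacone into the target.
2. The pyranone ring forms by intramolecular Mitsunobu ring closure (inversion) of a (3R)-β-hydroxy aryl ketone, which fixes C2 as S.
3. The β-hydroxy ketone comes from an A-ring aryllithium adding to a (3R)-β-hydroxy Weinreb amide. The (3R) carbinol comes from Noyori hydrogenation of a β-keto ester, the first stereocenter.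
4. The A-ring is built from phloroglucinol: mono-TBS (the future O1), bis-MOM, ortho-lithiation/geranylation between the two OMOM groups, then bromination. This fixes geranyl at C6 with no regiochemical ambiguity.

## Route

**Step 1**
Reactants: 1 (1-(3-hydroxy-4-methoxyphenyl)ethanone, isoacetovanillone); 2 (chloromethyl methyl ether, MOMCl)
Product: 3 (1-[3-(methoxymethoxy)-4-methoxyphenyl]ethanone)
Conditions: 2 (1.3 equiv), i-Pr2NEt, CH2Cl2, 0 °C→rt
Reagents that add atoms: 2, MOMCl, COCCl
Why: O-alkylation of the phenol gives the MOM acetal, which survives the organolithium, hydrogenation and Mitsunobu steps.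

**Step 2**
Reactants: 3; 4 (dimethyl carbonate)
Product: 5 (methyl 3-[3-(methoxymethoxy)-4-methoxyphenyl]-3-oxopropanoate)
Conditions: NaH, 4 (excess), cat. MeOH, THF, reflux; then AcOH quench
Reagents that add atoms: 4, dimethyl carbonate, COC(=O)OC
Why: Claisen-type methoxycarbonylation of the methyl-ketone enolate, driven by deprotonation of the product β-keto ester.

**Step 3**
Reactant: 5
Product: 6 (methyl (3R)-3-hydroxy-3-[3-(methoxymethoxy)-4-methoxyphenyl]propanoate)
Conditions: H2 (50 atm), Ru(OAc)2[(S)-BINAP] (1 mol%), MeOH, 50 °C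
Reagents that add atoms: none (H2 adds only hydrogen)
Why: Noyori asymmetric hydrogenation proceeds through a keto-ester chelate on Ru, and this sets the first stereocenter; (S)-BINAP delivers the (R)-carbinol (the CIP label differs from alkyl keto esters because Ar outranks CH2CO2Me).

**Step 4**
Reactants: 6; 7 (N,O-dimethylhydroxylamine hydrochloride)
Product: 8 ((3R)-3-hydroxy-N-methoxy-N-methyl-3-[3-(methoxymethoxy)-4-methoxyphenyl]propanamide)
Conditions: 7 (3 equiv), i-PrMgCl (6 equiv), THF, −20→0 °C
Reagents that add atoms: 7, CONC.Cl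
Why: Magnesium-amide aminolysis of the ester (Weinreb amidation); the alkoxide protects the free OH in situ, and the benzylic stereocenter is untouched.

**Step 5**
Reactants: 9 (phloroglucinol, 3 equiv); 10 (TBSCl, 1 equiv)
Product: 11 (5-[(tert-butyldimethylsilyl)oxy]benzene-1,3-diol)
Conditions: imidazole, DMF, 0 °C→rt
Reagents that add atoms: 10, CC(C)(C)[Si](C)(C)Cl
Why: Excess symmetrical triol gives statistical mono-O-silylation; this TBS marks the oxygen that becomes O1.

**Step 6**
Reactants: 11; 2 (MOMCl)
Product: 12 (tert-butyl{[3,5-bis(methoxymethoxy)]phenoxy}dimethylsilane)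
Conditions: 2 (2.6 equiv), i-Pr2NEt, CH2Cl2, 0 °C→rt
Reagents that add atoms: 2, MOMCl, COCCl
Why: Bis-MOM protection of the two remaining phenols; these become the 5-O and 7-O groups and act as ortho-directing groups.

**Step 7**
Reactants: 12; 13 ((E)-geranyl bromide)
Product: 14 (tert-butyl{[4-((2E)-3,7-dimethylocta-2,6-dien-1-yl)-3,5-bis(methoxymethoxy)phenyl]oxy}dimethylsilane)
Conditions: n-BuLi, THF, −78→−30 °C; then CuI (10 mol%), 13, −78 °C→rt
Reagents that add atoms: none (the geranyl group is supplied by reactant 13)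
Why: Directed ortho-metalation occurs at the only position flanked by two OMOM groups (complex-induced proximity effect), and Cu-catalysed SN2 alkylation with the allylic bromide keeps the E-alkene, placing geranyl at future C6.

**Step 8**
Reactants: 14; 15 (N-bromosuccinimide)
Product: 16 (tert-butyl{[2-bromo-4-geranyl-3,5-bis(methoxymethoxy)phenyl]oxy}dimethylsilane)
Conditions: 15 (1.0 equiv), MeCN, −20→0 °C, dark
Reagents that add atoms: 15, O=C1CCC(=O)N1Br
Why: Electrophilic aromatic bromination of the trioxygenated ring, which is far more nucleophilic than the trisubstituted alkene, at one of two equivalent sites ortho to O, giving a clean Br/Li-exchange handle.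

**Step 9**
Reactants: 16 (1.8 equiv); 8
Product: 17 ((3R)-1-{3-geranyl-6-[(tert-butyldimethylsilyl)oxy]-2,4-bis(methoxymethoxy)phenyl}-3-hydroxy-3-[3-(methoxymethoxy)-4-methoxyphenyl]propan-1-one)
Conditions: 16 + t-BuLi (3.6 equiv), THF, −78 °C, 20 min; add to the lithium alkoxide of 8 (from n-BuLi, 1.0 equiv), −78→−30 °C; sat. NH4Cl
Reagents that add atoms: none
Why: Br/Li exchange is faster than lateral lithiation of the geranyl CH2, and the aryllithium adds to the Weinreb amide, whose chelated intermediate stops at the ketone (acyl substitution); the carbinol configuration is retained.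

**Step 10**
Reactant: 17
Product: 18 ((3R)-1-{3-geranyl-6-hydroxy-2,4-bis(methoxymethoxy)phenyl}-3-hydroxy-3-[3-(methoxymethoxy)-4-methoxyphenyl]propan-1-one)
Conditions: TBAF (1.2 equiv), AcOH (1.2 equiv), THF, 0 °C
Reagents that add atoms: none
Why: Fluoride cleaves the aryl silyl ether selectively, and AcOH buffering avoids E1cB dehydration of the β-hydroxy ketone.

**Step 11**
Reactant: 18
Product: 19 ((2S)-6-geranyl-5,7-bis(methoxymethoxy)-2-[3-(methoxymethoxy)-4-methoxyphenyl]chroman-4-one)
Conditions: PPh3 (1.5 equiv), DIAD (1.5 equiv), THF (0.02 M), 0 °C→rt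
Reagents that add atoms: none
Why: Intramolecular Mitsunobu reaction, with the chelated 2'-phenol displacing the activated benzylic alkoxyphosphonium by SN2 inversion, so (R)-carbinol becomes (2S)-flavanone C2.

**Step 12**
Reactant: 19
Product: 20 ((2S)-4'-O-methyldiplacone: (2S)-6-geranyl-5,7-dihydroxy-2-(3-hydroxy-4-methoxyphenyl)chroman-4-one)
Conditions: p-TsOH·H2O (0.6 equiv), MeOH, 40 °C
Reagents that add atoms: none
Why: Acid-catalysed methanolysis/hydrolysis of the three aryl MOM acetals; the flavanone is acid-stable, so C2 does not racemize.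

**Step 13**
Reactants: 20; 21 (dioxygen)
Product: 22 (4'-O-methyldiplacol, target)
Conditions: recombinant flavanone 3-hydroxylase (the F3H from a screening panel that gives (2R,3R)-22, as E. coli lysate), 2-oxoglutarate (2 equiv), FeSO4 (0.1 equiv), sodium ascorbate, catalase, 50 mM Tris-HCl pH 7.5, 5% DMSO, air, 30 °C
Reagents that add atoms: 21, dioxygen, O=O
Why: The Fe(II)/2-oxoglutarate dioxygenase abstracts H-3 and rebounds OH on the face giving 2,3-trans (2R,3R); it accepts only (2S)-flavanones, so any (2R) contaminant stays unreacted and is removed, acting as an ee filter.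

## Compound list
1 | 1-(3-hydroxy-4-methoxyphenyl)ethanone | COc1ccc(C(C)=O)cc1O | starting material
2 | chloromethyl methyl ether (MOMCl) | COCCl | starting material
3 | 1-[3-(MOMO)-4-methoxyphenyl]ethanone | COc1ccc(C(C)=O)cc1OCOC | intermediate
4 | dimethyl carbonate | COC(=O)OC | starting material
5 | methyl 3-[3-(MOMO)-4-methoxyphenyl]-3-oxopropanoate | COC(=O)CC(=O)c1ccc(OC)c(OCOC)c1 | intermediate
6 | methyl (3R)-3-hydroxy-3-[3-(MOMO)-4-methoxyphenyl]propanoate | COC(=O)C[C@@H](O)c1ccc(OC)c(OCOC)c1 | intermediate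
7 | N,O-dimethylhydroxylamine hydrochloride | CONC.Cl | starting material
8 | (3R)-3-hydroxy-N-methoxy-N-methyl-3-[3-(MOMO)-4-methoxyphenyl]propanamide | CON(C)C(=O)C[C@@H](O)c1ccc(OC)c(OCOC)c1 | intermediate
9 | phloroglucinol | Oc1cc(O)cc(O)c1 | starting material
10 | tert-butyldimethylsilyl chloride | CC(C)(C)[Si](C)(C)Cl | starting material
11 | 5-(TBSO)benzene-1,3-diol | CC(C)(C)[Si](C)(C)Oc1cc(O)cc(O)c1 | intermediate
12 | TBS 3,5-bis(MOMO)phenyl ether | COCOc1cc(O[Si](C)(C)C(C)(C)C)cc(OCOC)c1 | intermediate
13 | (E)-geranyl bromide | CC(C)=CCC/C(C)=C/CBr | starting material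
14 | 4-geranyl-3,5-bis(MOMO)phenyl TBS ether | COCOc1cc(O[Si](C)(C)C(C)(C)C)cc(OCOC)c1C/C=C(\C)CCC=C(C)C | intermediate
15 | N-bromosuccinimide | O=C1CCC(=O)N1Br | starting material
16 | 2-bromo-4-geranyl-3,5-bis(MOMO)phenyl TBS ether | COCOc1c(Br)c(O[Si](C)(C)C(C)(C)C)cc(OCOC)c1C/C=C(\C)CCC=C(C)C | intermediate
17 | (3R)-β-hydroxy aryl ketone (aryl-OTBS) | COc1ccc([C@H](O)CC(=O)c2c(OCOC)c(C/C=C(\C)CCC=C(C)C)c(OCOC)cc2O[Si](C)(C)C(C)(C)C)cc1OCOC | intermediate
18 | (3R)-β-hydroxy 2'-hydroxyaryl ketone | COc1ccc([C@H](O)CC(=O)c2c(OCOC)c(C/C=C(\C)CCC=C(C)C)c(OCOC)cc2O)cc1OCOC | intermediate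
19 | (2S)-tri-O-MOM-4'-O-methyldiplacone | COc1ccc([C@H]2Oc3cc(OCOC)c(C/C=C(\C)CCC=C(C)C)c(OCOC)c3C(=O)C2)cc1OCOC | intermediate
20 | (2S)-4'-O-methyldiplacone | COc1ccc([C@H]2Oc3cc(O)c(C/C=C(\C)CCC=C(C)C)c(O)c3C(=O)C2)cc1O | intermediate
21 | dioxygen | O=O | starting material
22 | 4'-O-methyldiplacol (2R,3R) | COc1ccc([C@H]2Oc3cc(O)c(C/C=C(\C)CCC=C(C)C)c(O)c3C(=O)[C@@H]2O)cc1O | target

**Total steps:** 13. **Longest linear sequence:** 9 steps (1→3→5→6→8→17→18→19→20→22, or 9→11→12→14→16→17→…→22).

## Three steps most likely to fail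
1. **Step 13 (F3H).** The enzyme may not accept the lipophilic 6-geranyl, 4'-OMe flavanone, so conversion could be low. Fallback: chemical 3-hydroxylation of 19 by silyl enol ether formation (TMSOTf/Et3N) and Rubottom oxidation with DMDO, which attacks anti to the 2-aryl group to give the trans-3-OH, followed by the MOM removal of step 12.
2. **Step 11 (Mitsunobu).** The β-hydroxy ketone can eliminate to the chalcone, which would erode ee. Fallback: dehydrate 18 to the 2'-hydroxychalcone (MsCl/Et3N) and close it with a bifunctional cinchona-thiourea oxa-Michael catalyst to give the (2S)-flavanone, with step 13 acting as the ee filter.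
3. **Step 9 (hindered aryllithium addition).** Addition may be sluggish, and the β-hydroxy ketone may dehydrate. Fallback: desilylate 14 (TBAF) to the phenol and use intermolecular Mitsunobu on 6 (inversion) to make the aryl ether. Then saponify, and close the ketone by intramolecular Friedel–Crafts acylation (TFAA) to reach 19.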